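**Plan**

- Cuts, in retrosynthetic order: the MOM ether on O–C4'; the pyranone bonds C3–C4 and O1–C2, leading back to a MOM-protected chroman-2-one and methylketene dimer; the lactone of that chromanone (C2 and C3 from Meldrum's acid, bridge carbon from DMF); the C3'–prenyl bond (O-prenylation, then Claisen–Cope); the C5'–isobutyryl bond (Friedel–Crafts).
- Enabling feature: the C2' hydroxyl of benzene ring A is ortho to the C1' methylene bridge, so O–C2', C2', C1', the bridge CH2 and pyranone C3 and C2 form a latent 3,4-dihydrocoumarin lactone (ring C). Pyranone O1, C6 (ethyl), C5 (methyl) and C4 map onto the ring oxygen, C4, C3 and C2 of methylketene dimer.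
- Forward order: ring A is phloroglucinol throughout and receives acyl, prenyl, O-methyl and formyl groups in turn (steps 1–7). Lactone ring C closes in step 8. Pyranone ring B closes in step 11 in the same operation that opens ring C. Step 12 removes the MOM group.
- Stereochemistry: the target has no stereocentre and no stereogenic double bond. The centres of the racemic ketene dimer and of the transient acylation product disappear when ring B aromatises.

Key step: step 11

Assumption: locants are O1, C2–C6 for the pyranone and C1'–C6' for the benzene ring (C1' carries the CH2 bridge); the methylketene dimer is used as the racemic (Z)-β-lactone.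

**Route**

Step 1
Reactants: 1 phloroglucinol; 2 isobutyryl chloride
Product: 3 2-methyl-1-(2,4,6-trihydroxyphenyl)propan-1-one
Conditions: AlCl3 (3.5 equiv), CH2Cl2/MeNO2, 0 → 23 °C; then ice/aq. HCl
Reagents that add atoms: none
Why: Friedel–Crafts C-acylation of the symmetrical, strongly activated triphenol should stop at the monoketone because the first acyl group deactivates the ring.

Step 2
Reactants: 3 2-methyl-1-(2,4,6-trihydroxyphenyl)propan-1-one
Product: 4 1-[2-hydroxy-4,6-bis(methoxymethoxy)phenyl]-2-methylpropan-1-one
Conditions: MOMCl (2.3 equiv), iPr2NEt, CH2Cl2, 0 → 23 °C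
Reagents that add atoms: chloromethyl methyl ether, COCCl
Why: MOM ether formation (Williamson-type O-alkylation) under amine base should take the para hydroxyl and one ortho hydroxyl and leave the third, which is held in a hydrogen bond to the ketone.

Step 3
Reactants: 4 1-[2-hydroxy-4,6-bis(methoxymethoxy)phenyl]-2-methylpropan-1-one; 5 prenyl bromide
Product: 6 1-[2,4-bis(methoxymethoxy)-6-(3-methylbut-2-enyloxy)phenyl]-2-methylpropan-1-one
Conditions: K2CO3, acetone, reflux
Reagents that add atoms: none
Why: Williamson O-alkylation of the remaining phenol by the reactive allylic bromide under carbonate conditions, which favour oxygen over carbon alkylation.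

Step 4
Reactants: 6 1-[2,4-bis(methoxymethoxy)-6-(3-methylbut-2-enyloxy)phenyl]-2-methylpropan-1-one
Product: 8 1-[6-hydroxy-2,4-bis(methoxymethoxy)-3-(3-methylbut-2-enyl)phenyl]-2-methylpropan-1-one, via ortho-dienone 7 (not isolated)
Conditions: N,N-diethylaniline, 200 °C, sealed tube
Reagents that add atoms: none
Why: Aromatic Claisen rearrangement to the one ortho carbon that bears hydrogen gives dienone 7, whose 1,5-diene should undergo Cope rearrangement to the para carbon between the two MOM ethers (para-Claisen–Cope), delivering an un-inverted prenyl group and regenerating the chelated phenol.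

Step 5
Reactants: 8 1-[6-hydroxy-2,4-bis(methoxymethoxy)-3-(3-methylbut-2-enyl)phenyl]-2-methylpropan-1-one
Product: 9 1-[6-methoxy-2,4-bis(methoxymethoxy)-3-(3-methylbut-2-enyl)phenyl]-2-methylpropan-1-one
Conditions: MeI, K2CO3, DMF, 23 °C
Reagents that add atoms: iodomethane, CI
Why: Williamson methylation of the single free phenol fixes the methoxy group ortho to the ketone and para to the prenyl group.

Step 6
Reactants: 9 1-[6-methoxy-2,4-bis(methoxymethoxy)-3-(3-methylbut-2-enyl)phenyl]-2-methylpropan-1-one
Product: 10 1-[2,4-dihydroxy-6-methoxy-3-(3-methylbut-2-enyl)phenyl]-2-methylpropan-1-one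
Conditions: aq. HCl (3 M), MeOH, 23 °C
Reagents that add atoms: none
Why: Acid-catalysed acetal exchange with methanol removes both MOM ethers under conditions of the kind used for prenylated acylphloroglucinols at room temperature.

Step 7
Reactants: 10 1-[2,4-dihydroxy-6-methoxy-3-(3-methylbut-2-enyl)phenyl]-2-methylpropan-1-one
Product: 12 2,4-dihydroxy-6-methoxy-5-(2-methylpropanoyl)-3-(3-methylbut-2-enyl)benzaldehyde, via aryl iminium chloride 11 (not isolated)
Conditions: POCl3, DMF, EtOAc, 0 → 23 °C; then H2O, 23 °C
Reagents that add atoms: N,N-dimethylformamide, CN(C)C=O; water, O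
Why: Vilsmeier–Haack formylation can only occur at the one unsubstituted ring carbon, which is ortho or para to three oxygen substituents, and hydrolysis of iminium salt 11 gives the aldehyde.

Step 8
Reactants: 12 2,4-dihydroxy-6-methoxy-5-(2-methylpropanoyl)-3-(3-methylbut-2-enyl)benzaldehyde; 13 Meldrum's acid
Product: 17 7-hydroxy-5-methoxy-6-(2-methylpropanoyl)-8-(3-methylbut-2-enyl)chroman-2-one, via arylidene Meldrum's acid 14 (not isolated), via benzyl Meldrum's acid 15 (not isolated), via 2-oxochromane-3-carboxylic acid 16 (not isolated)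
Conditions: diethyl 2,6-dimethyl-1,4-dihydropyridine-3,5-dicarboxylate (Hantzsch ester, 1.1 equiv), L-proline (20 mol%), EtOH, 23 °C; evaporation of EtOH; then pyridine, 100 °C; dilute aq. HCl work-up
Reagents that add atoms: none
Why: Proline-catalysed reductive Knoevenagel alkylation of Meldrum's acid (condensation to 14, Hantzsch ester hydride transfer to 15) is followed on heating by attack of the only hydroxyl ortho to the new benzyl group on a Meldrum's carbonyl with loss of acetone, and by decarboxylation of the malonic half-ester 16.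

Step 9
Reactants: 17 7-hydroxy-5-methoxy-6-(2-methylpropanoyl)-8-(3-methylbut-2-enyl)chroman-2-one
Product: 18 5-methoxy-7-(methoxymethoxy)-6-(2-methylpropanoyl)-8-(3-methylbut-2-enyl)chroman-2-one
Conditions: NaH (1.05 equiv), MOMCl, THF/DMF, 0 °C
Reagents that add atoms: chloromethyl methyl ether, COCCl
Why: Williamson MOM ether formation on the sodium phenoxide, since the chelated phenol is far more acidic than the lactone CH2 and one equivalent of NaH deprotonates only it.

Step 10
Reactants: 19 propanoyl chloride (two molecules per molecule of product)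
Product: 21 (Z)-4-ethylidene-3-methyloxetan-2-one (racemic methylketene dimer), via methylketene 20 (not isolated)
Conditions: Et3N (1.0 equiv per acid chloride), Et2O, 0 → 35 °C; filtration; distillation under reduced pressure
Reagents that add atoms: propanoyl chloride (the second molecule of 19), CCC(=O)Cl
Why: Dehydrochlorination of each of two acid chloride molecules gives methylketene 20, and two molecules of 20 combine by formal [2+2] addition of the C=C bond of one to the C=O bond of the other to give the β-lactone, the standard preparation of aldoketene dimers.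

Step 11
Reactants: 18 5-methoxy-7-(methoxymethoxy)-6-(2-methylpropanoyl)-8-(3-methylbut-2-enyl)chroman-2-one; 21 (Z)-4-ethylidene-3-methyloxetan-2-one
Product: 23 6-ethyl-4-hydroxy-3-{[2-hydroxy-6-methoxy-4-(methoxymethoxy)-5-(2-methylpropanoyl)-3-(3-methylbut-2-enyl)phenyl]methyl}-5-methyl-2H-pyran-2-one, via 3-(2-methyl-3-oxopentanoyl)chromanone 22 (not isolated)
Conditions: LiN(SiMe3)2 (1.05 equiv), THF, −78 °C (18 added to the base); 21 (1.1 equiv), −78 → 23 °C; cold 0.5 M aq. HCl
Reagents that add atoms: none
Why: Proposed new method: the lithium enolate of aryl lactone 18 should attack the strained acyl carbon of β-lactone 21 in a Claisen-type C-acylation (pyranone C3–C4 bond), and acyl–oxygen cleavage frees the enolate of an ethyl ketone, which is protonated at its ethylidene carbon by the newly acidified lactone α-hydrogen to give tricarbonyl compound 22 as its stabilised anion. Through the C5 enolate form of that anion, the oxygen on the ethyl-bearing carbon then adds to the aryl lactone carbonyl in a 6-exo-trig closure (O1–C2 bond), the tetrahedral intermediate expels the C2' phenoxide so that ring B closes as ring C opens, and enolisation of the resulting pyran-2,4-dione across C3–C4 gives the aromatic 4-hydroxypyranone anion. The closest known reactions are acetoacetylation of carbon nucleophiles by diketene, opening of alkylketene dimers at the acyl carbon by lithium amides, and base-induced closure of 3,5-dioxo esters and O-acylsalicylates to 4-hydroxypyranones and 4-hydroxycoumarins. No stereocentre is created, and the centres of racemic 21 and of 22 are erased by the final enolisation. The step needs enolisation at the lactone CH2 and not the isobutyryl methine, acylation at carbon and not oxygen, and ring closure through oxygen and not carbon: the ketone is twisted between two ortho substituents with a tertiary α-hydrogen, lithium enolates react with ester-type acyl donors at carbon, and with one equivalent of strong base the terminal ethyl group is never deprotonated, which excludes Claisen closure to a phloroglucinol. Relief of β-lactone strain and exchange of an aryl ester for a delocalised pyranone anion should make the overall change downhill.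

Step 12
Reactants: 23 6-ethyl-4-hydroxy-3-{[2-hydroxy-6-methoxy-4-(methoxymethoxy)-5-(2-methylpropanoyl)-3-(3-methylbut-2-enyl)phenyl]methyl}-5-methyl-2H-pyran-2-one
Product: 24 6-ethyl-4-hydroxy-3-{[2,4-dihydroxy-6-methoxy-5-(2-methylpropanoyl)-3-(3-methylbut-2-enyl)phenyl]methyl}-5-methyl-2H-pyran-2-one (CNP0149198.0)
Conditions: HCl (1 M in MeOH), 23 °C
Reagents that add atoms: none
Why: Acid-catalysed acetal exchange cleaves the MOM ether, which is activated by chelation to the ortho ketone, under conditions expected to spare the prenyl group and the pyranone.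

**Compound list**

1 | phloroglucinol | Oc1cc(O)cc(O)c1 | starting material
2 | isobutyryl chloride | CC(C)C(Cl)=O | starting material
3 | 2-methyl-1-(2,4,6-trihydroxyphenyl)propan-1-one | CC(C)C(=O)c1c(O)cc(O)cc1O | intermediate
4 | 1-[2-hydroxy-4,6-bis(methoxymethoxy)phenyl]-2-methylpropan-1-one | CC(C)C(=O)c1c(O)cc(OCOC)cc1OCOC | intermediate
5 | prenyl bromide (1-bromo-3-methylbut-2-ene) | CC(C)=CCBr | starting material
6 | 1-[2,4-bis(methoxymethoxy)-6-(3-methylbut-2-enyloxy)phenyl]-2-methylpropan-1-one | CC(C)C(=O)c1c(OCC=C(C)C)cc(OCOC)cc1OCOC | intermediate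
7 | 3,5-bis(methoxymethoxy)-6-(2-methylbut-3-en-2-yl)-2-(2-methylpropanoyl)cyclohexa-2,4-dien-1-one, racemic ortho-dienone (not isolated) | O=C1C(C(C)(C)C=C)C(OCOC)=CC(OCOC)=C1C(=O)C(C)C | intermediate
8 | 1-[6-hydroxy-2,4-bis(methoxymethoxy)-3-(3-methylbut-2-enyl)phenyl]-2-methylpropan-1-one | CC(C)C(=O)c1c(O)cc(OCOC)c(CC=C(C)C)c1OCOC | intermediate
9 | 1-[6-methoxy-2,4-bis(methoxymethoxy)-3-(3-methylbut-2-enyl)phenyl]-2-methylpropan-1-one | CC(C)C(=O)c1c(OC)cc(OCOC)c(CC=C(C)C)c1OCOC | intermediate
10 | 1-[2,4-dihydroxy-6-methoxy-3-(3-methylbut-2-enyl)phenyl]-2-methylpropan-1-one | CC(C)C(=O)c1c(OC)cc(O)c(CC=C(C)C)c1O | intermediate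
11 | N-{[2,4-dihydroxy-6-methoxy-5-(2-methylpropanoyl)-3-(3-methylbut-2-enyl)phenyl]methylidene}-N-methylmethanaminium chloride (not isolated) | CC(C)C(=O)c1c(OC)c(C=[N+](C)C)c(O)c(CC=C(C)C)c1O.[Cl-] | intermediate
12 | 2,4-dihydroxy-6-methoxy-5-(2-methylpropanoyl)-3-(3-methylbut-2-enyl)benzaldehyde | O=Cc1c(O)c(CC=C(C)C)c(O)c(C(=O)C(C)C)c1OC | intermediate
13 | Meldrum's acid (2,2-dimethyl-1,3-dioxane-4,6-dione) | CC1(C)OC(=O)CC(=O)O1 | starting material
14 | 5-{[2,4-dihydroxy-6-methoxy-5-(2-methylpropanoyl)-3-(3-methylbut-2-enyl)phenyl]methylidene}-2,2-dimethyl-1,3-dioxane-4,6-dione (not isolated) | CC1(C)OC(=O)C(=Cc2c(O)c(CC=C(C)C)c(O)c(C(=O)C(C)C)c2OC)C(=O)O1 | intermediate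
15 | 5-{[2,4-dihydroxy-6-methoxy-5-(2-methylpropanoyl)-3-(3-methylbut-2-enyl)phenyl]methyl}-2,2-dimethyl-1,3-dioxane-4,6-dione (not isolated) | CC1(C)OC(=O)C(Cc2c(O)c(CC=C(C)C)c(O)c(C(=O)C(C)C)c2OC)C(=O)O1 | intermediate
16 | 7-hydroxy-5-methoxy-6-(2-methylpropanoyl)-8-(3-methylbut-2-enyl)-2-oxochromane-3-carboxylic acid, racemic (not isolated) | OC(=O)C1Cc2c(OC)c(C(=O)C(C)C)c(O)c(CC=C(C)C)c2OC1=O | intermediate
17 | 7-hydroxy-5-methoxy-6-(2-methylpropanoyl)-8-(3-methylbut-2-enyl)chroman-2-one | O=C1CCc2c(OC)c(C(=O)C(C)C)c(O)c(CC=C(C)C)c2O1 | intermediate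
18 | 5-methoxy-7-(methoxymethoxy)-6-(2-methylpropanoyl)-8-(3-methylbut-2-enyl)chroman-2-one | COCOc1c(CC=C(C)C)c2OC(=O)CCc2c(OC)c1C(=O)C(C)C | intermediate
19 | propanoyl chloride | CCC(Cl)=O | starting material
20 | methylketene (not isolated) | CC=C=O | intermediate
21 | (Z)-4-ethylidene-3-methyloxetan-2-one, racemic methylketene dimer | C/C=C1\OC(=O)C1C | intermediate
22 | 5-methoxy-7-(methoxymethoxy)-3-(2-methyl-3-oxopentanoyl)-6-(2-methylpropanoyl)-8-(3-methylbut-2-enyl)chroman-2-one, diastereomer mixture drawn in the keto form (not isolated) | CCC(=O)C(C)C(=O)C1Cc2c(OC)c(C(=O)C(C)C)c(OCOC)c(CC=C(C)C)c2OC1=O | intermediate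
23 | 6-ethyl-4-hydroxy-3-{[2-hydroxy-6-methoxy-4-(methoxymethoxy)-5-(2-methylpropanoyl)-3-(3-methylbut-2-enyl)phenyl]methyl}-5-methyl-2H-pyran-2-one | CCc1oc(=O)c(Cc2c(O)c(CC=C(C)C)c(OCOC)c(C(=O)C(C)C)c2OC)c(O)c1C | intermediate
24 | 6-ethyl-4-hydroxy-3-{[2,4-dihydroxy-6-methoxy-5-(2-methylpropanoyl)-3-(3-methylbut-2-enyl)phenyl]methyl}-5-methyl-2H-pyran-2-one | CCc1oc(=O)c(Cc2c(O)c(CC=C(C)C)c(O)c(C(=O)C(C)C)c2OC)c(O)c1C | target

**Count**

Total steps: 12. Longest linear sequence: 11 steps (steps 1–9, 11, 12); step 10 is a one-step side branch.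

**Steps most likely to fail**

1. Step 11 (proposed method). The enolate may be lost to proton exchange with the ketone methine or to self-condensation, acylation may go to oxygen, or the tricarbonyl anion may not translactonise. A first remedy inside the step would be DBU after the acylation.
Fallback with known chemistry, from 10 to target 24, without the lactone: the dianion of methyl 3-oxopentanoate (NaH, then n-BuLi) is acylated at C4 with N-methoxy-N-methylpropanamide to give methyl 4-methyl-3,5-dioxoheptanoate F1. DBU in hot toluene closes it to 6-ethyl-4-hydroxy-5-methyl-2H-pyran-2-one F2. Eschenmoser's salt converts F2 into 3-[(dimethylamino)methyl]-6-ethyl-4-hydroxy-5-methyl-2H-pyran-2-one F3. Heating F3 with an excess of 10 in MeCN should eliminate dimethylamine to the 3-methylenepyrandione, which alkylates the single free ring carbon of 10 and gives 24 directly.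

2. Step 8. The phenol may close onto the alkylidene Meldrum's acid before hydride transfer, stranding material at the unsaturated coumarin acid, or decarboxylation may be incomplete.
Fallback from 12 to 17, building the ring at the coumarin oxidation level and reducing afterwards: Knoevenagel condensation of 12 with diethyl malonate (piperidinium acetate, EtOH, reflux) gives ethyl 7-hydroxy-5-methoxy-6-(2-methylpropanoyl)-8-(3-methylbut-2-enyl)-2-oxo-2H-chromene-3-carboxylate F4. Conjugate reduction of the doubly activated alkene with NaBH4 (THF/EtOH, 0 °C) gives ethyl 7-hydroxy-5-methoxy-6-(2-methylpropanoyl)-8-(3-methylbut-2-enyl)-2-oxochromane-3-carboxylate F5. Krapcho dealkoxycarbonylation (LiCl, wet DMSO, 130 °C) with an acidic work-up to re-close any opened lactone returns to 17.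

3. Step 7. Acid released in the Vilsmeier reaction may add a flanking phenol across the prenyl double bond (chroman formation), or the phenols may be consumed by O-formylation.
Fallback from 10 to 17, without an aldehyde: aminomethylation of 10 with Eschenmoser's salt (CH2Cl2, 23 °C) at the one free ring carbon gives 1-[3-[(dimethylamino)methyl]-4,6-dihydroxy-2-methoxy-5-(3-methylbut-2-enyl)phenyl]-2-methylpropan-1-one F6. Heating F6 with Meldrum's acid 13 in toluene/pyridine (100 °C) should expel dimethylamine to an ortho-quinone methide, which adds 13 to give 15. This then lactonises and decarboxylates through 16 to 17. F6 has no free ring position, so the quinone methide cannot form a diarylmethane.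

**Further compounds**

F1 | step 11 | methyl 4-methyl-3,5-dioxoheptanoate | CCC(=O)C(C)C(=O)CC(=O)OC
F2 | step 11 | 6-ethyl-4-hydroxy-5-methyl-2H-pyran-2-one | CCc1oc(=O)cc(O)c1C
F3 | step 11 | 3-[(dimethylamino)methyl]-6-ethyl-4-hydroxy-5-methyl-2H-pyran-2-one | CCc1oc(=O)c(CN(C)C)c(O)c1C
F4 | step 8 | ethyl 7-hydroxy-5-methoxy-6-(2-methylpropanoyl)-8-(3-methylbut-2-enyl)-2-oxo-2H-chromene-3-carboxylate | CCOC(=O)c1cc2c(OC)c(C(=O)C(C)C)c(O)c(CC=C(C)C)c2oc1=O
F5 | step 8 | ethyl 7-hydroxy-5-methoxy-6-(2-methylpropanoyl)-8-(3-methylbut-2-enyl)-2-oxochromane-3-carboxylate, racemic | CCOC(=O)C1Cc2c(OC)c(C(=O)C(C)C)c(O)c(CC=C(C)C)c2OC1=O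
F6 | step 7 | 1-[3-[(dimethylamino)methyl]-4,6-dihydroxy-2-methoxy-5-(3-methylbut-2-enyl)phenyl]-2-methylpropan-1-one | CN(C)Cc1c(O)c(CC=C(C)C)c(O)c(C(=O)C(C)C)c1OC
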